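All constants were set for the occasion; the result is computed.

Read from late times backwards: no step of this scheme removes a living end, so once initiator has stopped feeding them their number stands still, and the reckoning below counts how many ends a flask holds and how many turnovers they get through.

    free monomer + living end → monomer in chains + living end, rate k1*[living end]*[free monomer] (k1 = 3.80 L mol⁻¹ s⁻¹, Ea1 = 42.0 kJ mol⁻¹)
    2 initiator → spent initiator (k2 = 44.5 L mol⁻¹ s⁻¹, Ea2 = 36.0 kJ mol⁻¹)
    free monomer + initiator → living end + monomer in chains (k3 = 0.130 L mol⁻¹ s⁻¹, Ea3 = 66.0 kJ mol⁻¹)
    (constants at 25 °C)

- maple: free monomer 0.39 M; initiator 2 mol%; temperature 25 °C; time 1.0 min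
- ash: free monomer 0.39 M; initiator 2 mol%; temperature 40 °C; time 1.0 min

- for a step with 2 of a species take k times the square, and two of it per event
- the list of constants is for 25 °C, to be carried to other temperatures by the activation energies

1. which of these there is most of at the end, counted by the free monomer in it, maple (monomer in chains / free monomer)
2. which of these there is most of at the end, counted by the free monomer in it, ash (monomer in chains / free monomer)
3. final amount of the leader among these, as a percentage of the free monomer charged, in maple
4. final amount of the leader among these, as a percentage of the free monomer charged, in ash

Maple charges 0.00780 M of initiator. At that charge each initiator burns against its own kind at a pace of 0.694 s⁻¹, faster than the 0.0507 s⁻¹ at which step 3 takes it, but the burn slows as initiator thins. With free monomer held near its charge, summing the share that goes to step 3 gives living ends = charge × (step 3 pace / burn pace) × ln(1 + burn pace / step 3 pace). That is 0.00153 M for maple. Step 1 is then pseudo-first-order in free monomer, and over 1.0 min its rate constant times these ends gives 0.349, which leaves 70.5% of the free monomer.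

The weak link is that all the ends were counted from time zero. But the last initiator, with the burn thinned, decays at the pace of step 3, on a reckoned time of 19.7 s. Taking the average end as 0.5 of that time late costs maple 9.86 s. The turnovers, meaning the rate constant of step 1 times the living ends times the time less this lag, are then 0.292, and the free monomer left is the exponential of minus the turnovers. So the reckoning puts free monomer in the lead in maple at 74.7%.

Ash at 40 °C quickens step 1 by 2.25, step 2 by 2.00 and step 3 by 3.58. The same sum gives 0.00220 M living ends and a lag of 2.75 s, so 1.08 turnovers. The reckoning puts monomer in chains in the lead in ash at 66.0%.

The forecast names free monomer at 75% for maple and monomer in chains at 64% for ash, on the ground that “those ends then persist and propagate for the rest of the minute”. For ash the hand figure stands higher than the forecast's.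

The simulation gives free monomer at 74.7% in maple and monomer in chains at 65.3% in ash.

Maple's free monomer reads as 0.292 turnovers against the 0.292 reckoned. A neighbour of maple carries 8 mol% of initiator. Its charge of 0.0312 M burns at 2.78 s⁻¹, and the same sum gives 0.00229 M living ends, 1.50 times those of maple for 4.00 times the initiator. With the lag of maple that makes 0.436 turnovers and 64.7% free monomer left. The simulated neighbour holds 0.00221 M living ends and 63.4% free monomer after 1.00 min.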